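**Retrosynthetic overview**
- Target ⇒ macrocyclic diamine: one NH–CH(CH3) unit of the C2-symmetric diamine is dehydrogenated to the C(CH3)=N ketimine in the last step.
- Macrocyclic diamine ⇒ two molecules of N-sulfonyl carpamic acid by head-to-tail macrodilactonisation (26-membered ring), then N-deprotection.
- Carpamic acid ⇒ cis-6-allyl-2-methyl-dihydropyridin-3-one + hept-6-en-1-ol: cross-metathesis, alcohol → acid, hydrogenation, cis-selective ketone reduction.
- Dihydropyridinone ⇒ (S)-1-(furan-2-yl)ethylamine: key step is the aza-Achmatowicz oxidative ring expansion of the furan, followed by cis-selective allylation of the N-sulfonyliminium ion.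
- Ring order: six-membered N-ring (ring expansion, monomer) → 26-membered dilactone → cyclic imine ring (from one piperidine).

Assumption: enantiopure (S)-1-(furan-2-yl)ethan-1-amine, allyltrimethylsilane and hept-6-en-1-ol are bought. SES = 2-(trimethylsilyl)ethanesulfonyl.

**Step 1**
Reactants: 1 (1S)-1-(furan-2-yl)ethan-1-amine
Product: 2 N-[(1S)-1-(furan-2-yl)ethyl]-2-(trimethylsilyl)ethane-1-sulfonamide
Conditions: SES-Cl, Et3N, CH2Cl2, 0 °C → rt
Reagents that add atoms: 2-(trimethylsilyl)ethanesulfonyl chloride (SES-Cl), C[Si](C)(C)CCS(=O)(=O)Cl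
Why: N-sulfonylation of the primary amine leaves the stereocentre untouched; the sulfonamide N–H is needed for the ring expansion, the sulfonyl group enforces A(1,3) strain for the later cis-selective steps, and SES is cleaved by fluoride.

**Step 2**
Reactants: 2 N-[(1S)-1-(furan-2-yl)ethyl]-2-(trimethylsilyl)ethane-1-sulfonamide
Product: 3 (2S)-6-hydroxy-2-methyl-1-SES-1,6-dihydropyridin-3(2H)-one (C6 epimers)
Conditions: mCPBA, CH2Cl2, 0 °C → rt
Reagents that add atoms: mCPBA (3-chloroperoxybenzoic acid), OOC(=O)c1cccc(Cl)c1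
Why: aza-Achmatowicz rearrangement: the peracid oxidises the furan to the cis-enedione and the sulfonamide nitrogen closes onto the aldehyde, expanding the five-membered furan to the six-membered dihydropyridinone; the C2 stereocentre is carried through.

**Step 3**
Reactants: 3 (2S)-6-hydroxy-2-methyl-1-SES-1,6-dihydropyridin-3(2H)-one; 4 allyltrimethylsilane
Product: 6 (2S,6R)-2-methyl-6-(prop-2-en-1-yl)-1-SES-1,6-dihydropyridin-3(2H)-one, via N-sulfonyliminium ion 5 (not isolated)
Conditions: BF3·OEt2, CH2Cl2, −78 → 0 °C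
Reagents that add atoms: none
Why: Hosomi–Sakurai allylation of the N-sulfonyliminium ion; A(1,3) strain with the sulfonyl group holds the 2-methyl group axial and the allylsilane adds axially on the same side, giving the 2,6-cis product (new centre 6R), the outcome established for N-tosyl analogues.

**Step 4**
Reactants: 6 (2S,6R)-2-methyl-6-(prop-2-en-1-yl)-1-SES-1,6-dihydropyridin-3(2H)-one; 7 hept-6-en-1-ol
Product: 8 (2S,6R)-6-[(2E)-8-hydroxyoct-2-en-1-yl]-2-methyl-1-SES-1,6-dihydropyridin-3(2H)-one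
Conditions: 7 (3 equiv), second-generation Grubbs catalyst RuCl2(=CHPh)(PCy3)(H2IMes) (5 mol %), CH2Cl2, 40 °C
Reagents that add atoms: none
Why: olefin cross-metathesis of the terminal allyl group with excess terminal alkenol; the cyclic enone does not take part and the E/Z ratio is irrelevant because the alkene is hydrogenated in step 6.

**Step 5**
Reactants: 8 (2S,6R)-6-[(2E)-8-hydroxyoct-2-en-1-yl]-2-methyl-1-SES-1,6-dihydropyridin-3(2H)-one
Product: 9 (6E)-8-[(2R,6S)-6-methyl-5-oxo-1-SES-1,2,5,6-tetrahydropyridin-2-yl]oct-6-enoic acid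
Conditions: TEMPO (cat.), PhI(OAc)2, MeCN/H2O, rt
Reagents that add atoms: water, O
Why: TEMPO-catalysed oxidation takes the primary alcohol through the aldehyde hydrate to the carboxylic acid and leaves the enone, the alkene and the sulfonamide untouched.

**Step 6**
Reactants: 9 (6E)-8-[(2R,6S)-6-methyl-5-oxo-1-SES-1,2,5,6-tetrahydropyridin-2-yl]oct-6-enoic acid
Product: 11 8-[(2R,5S,6S)-5-hydroxy-6-methyl-1-SES-piperidin-2-yl]octanoic acid (N-SES carpamic acid), via saturated keto acid 10 (not isolated)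
Conditions: H2 (1 atm), 10% Pd/C, MeOH, rt; filter; then NaBH4, −40 → 0 °C
Reagents that add atoms: none
Why: heterogeneous catalytic hydrogenation saturates both C=C bonds, then borohydride reduces the ketone by axial attack anti to the axial 2-methyl group of the N-sulfonyl chair, giving the all-cis alcohol (new centre 5S).

**Step 7**
Reactants: 11 N-SES carpamic acid (two molecules)
Product: 14 N,N'-bis-SES macrocyclic diamine, via mixed anhydride 12 (not isolated), via linear dimer anhydride 13 (not isolated)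
Conditions: 2,4,6-Cl3C6H2COCl, Et3N, THF, rt; then slow addition to DMAP, toluene, 90 °C (5 mM)
Reagents that add atoms: none
Why: Yamaguchi esterification run as a head-to-tail cyclodimerisation (macrodilactonisation), the mode known for N-protected carpamic acids; acylation occurs at the carbonyl carbon, so no stereocentre is affected.

**Step 8**
Reactants: 14 N,N'-bis-SES macrocyclic diamine
Product: 15 macrocyclic diamine
Conditions: CsF, DMF, 95 °C
Reagents that add atoms: none
Why: fluoride-induced β-elimination of the SES groups (attack at silicon, loss of ethene and SO2) frees both secondary amines without touching the two lactone esters or any stereocentre.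

**Step 9**
Reactants: 15 macrocyclic diamine
Product: 18 CNP0304114.1, via mono-ammonium salt 16 (not isolated), via N-chloro ammonium salt 17 (not isolated)
Conditions: HNTf2 (1.00 equiv), CH2Cl2, −40 °C; NCS (1.05 equiv), −40 → 0 °C; then DBU (3 equiv), 0 °C → rt
Reagents that add atoms: none
Why: Proposed new method: proton-gated desymmetrising dehydrogenation of a C2-symmetric macrocyclic diamine. One equivalent of a strong acid with a weakly coordinating anion puts one proton on each macrocycle, the dication being disfavoured by charge repulsion in CH2Cl2. Only the unprotonated nitrogen can attack NCS, and once it is N-chlorinated it is no longer basic, so the proton is locked on the other nitrogen and shields it. DBU then frees that ammonium and effects anti-periplanar dehydrochlorination of the chloramine. The transition state carries carbanion character at the α-carbon, so the axial C–H of the methyl-bearing carbon, antiperiplanar to the vicinal C–O(acyl) bond, is removed in preference to the C–H on the chain side. This forms the C(CH3)=N bond and leaves the 2R and 5S centres of that ring untouched. Closest known reaction types: mono-acylation of symmetric diamines through their mono-hydrochlorides, and base-induced dehydrohalogenation of N-chloro piperidines to cyclic imines.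

**Compound list**
1 | (1S)-1-(furan-2-yl)ethan-1-amine | C[C@H](N)c1ccco1 | starting material
2 | N-[(1S)-1-(furan-2-yl)ethyl]-2-(trimethylsilyl)ethane-1-sulfonamide | C[C@H](NS(=O)(=O)CC[Si](C)(C)C)c1ccco1 | intermediate
3 | (2S)-6-hydroxy-2-methyl-1-{[2-(trimethylsilyl)ethyl]sulfonyl}-1,6-dihydropyridin-3(2H)-one, C6 epimers | C[C@H]1C(=O)C=CC(O)N1S(=O)(=O)CC[Si](C)(C)C | intermediate
4 | allyltrimethylsilane | C=CC[Si](C)(C)C | starting material
5 | (2S)-2-methyl-3-oxo-1-{[2-(trimethylsilyl)ethyl]sulfonyl}-2,3-dihydropyridin-1-ium hydroxytrifluoroborate | C[C@H]1C(=O)C=CC=[N+]1S(=O)(=O)CC[Si](C)(C)C.O[B-](F)(F)F | intermediate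
6 | (2S,6R)-2-methyl-6-(prop-2-en-1-yl)-1-{[2-(trimethylsilyl)ethyl]sulfonyl}-1,6-dihydropyridin-3(2H)-one | C[C@H]1C(=O)C=C[C@@H](CC=C)N1S(=O)(=O)CC[Si](C)(C)C | intermediate
7 | hept-6-en-1-ol | OCCCCCC=C | starting material
8 | (2S,6R)-6-[(2E)-8-hydroxyoct-2-en-1-yl]-2-methyl-1-{[2-(trimethylsilyl)ethyl]sulfonyl}-1,6-dihydropyridin-3(2H)-one | C[C@H]1C(=O)C=C[C@@H](C/C=C/CCCCCO)N1S(=O)(=O)CC[Si](C)(C)C | intermediate
9 | (6E)-8-[(2R,6S)-6-methyl-5-oxo-1-{[2-(trimethylsilyl)ethyl]sulfonyl}-1,2,5,6-tetrahydropyridin-2-yl]oct-6-enoic acid | C[C@H]1C(=O)C=C[C@@H](C/C=C/CCCCC(=O)O)N1S(=O)(=O)CC[Si](C)(C)C | intermediate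
10 | 8-[(2R,6S)-6-methyl-5-oxo-1-{[2-(trimethylsilyl)ethyl]sulfonyl}piperidin-2-yl]octanoic acid | C[C@H]1C(=O)CC[C@@H](CCCCCCCC(=O)O)N1S(=O)(=O)CC[Si](C)(C)C | intermediate
11 | 8-[(2R,5S,6S)-5-hydroxy-6-methyl-1-{[2-(trimethylsilyl)ethyl]sulfonyl}piperidin-2-yl]octanoic acid | C[C@H]1[C@@H](O)CC[C@@H](CCCCCCCC(=O)O)N1S(=O)(=O)CC[Si](C)(C)C | intermediate
12 | mixed anhydride of 11 and 2,4,6-trichlorobenzoic acid | C[C@H]1[C@@H](O)CC[C@@H](CCCCCCCC(=O)OC(=O)c2c(Cl)cc(Cl)cc2Cl)N1S(=O)(=O)CC[Si](C)(C)C | intermediate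
13 | linear head-to-tail ester dimer of 11, terminal acid as its 2,4,6-trichlorobenzoic mixed anhydride | C[C@H]1[C@@H](O)CC[C@@H](CCCCCCCC(=O)O[C@H]2CC[C@@H](CCCCCCCC(=O)OC(=O)c3c(Cl)cc(Cl)cc3Cl)N(S(=O)(=O)CC[Si](C)(C)C)[C@H]2C)N1S(=O)(=O)CC[Si](C)(C)C | intermediate
14 | (1S,11R,13S,14S,24R,26S)-13,26-dimethyl-12,25-bis{[2-(trimethylsilyl)ethyl]sulfonyl}-2,15-dioxa-12,25-diazatricyclo[22.2.2.2(11,14)]triacontane-3,16-dione | C[C@H]1[C@@H](O3)CC[C@@H](CCCCCCCC(=O)O[C@H]2CC[C@@H](CCCCCCCC3=O)N(S(=O)(=O)CC[Si](C)(C)C)[C@H]2C)N1S(=O)(=O)CC[Si](C)(C)C | intermediate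
15 | (1S,11R,13S,14S,24R,26S)-13,26-dimethyl-2,15-dioxa-12,25-diazatricyclo[22.2.2.2(11,14)]triacontane-3,16-dione | C[C@H]1[C@@H](O3)CC[C@@H](CCCCCCCC(=O)O[C@H]2CC[C@@H](CCCCCCCC3=O)N[C@H]2C)N1 | intermediate
16 | mono-ammonium bis(trifluoromethanesulfonyl)imide salt of 15 | C[C@H]1[C@@H](O3)CC[C@@H](CCCCCCCC(=O)O[C@H]2CC[C@@H](CCCCCCCC3=O)[NH2+][C@H]2C)N1.FC(F)(F)S(=O)(=O)[N-]S(=O)(=O)C(F)(F)F | intermediate
17 | N-chloro derivative of 15, other nitrogen as ammonium bis(trifluoromethanesulfonyl)imide | C[C@H]1[C@@H](O3)CC[C@@H](CCCCCCCC(=O)O[C@H]2CC[C@@H](CCCCCCCC3=O)[NH2+][C@H]2C)N1Cl.FC(F)(F)S(=O)(=O)[N-]S(=O)(=O)C(F)(F)F | intermediate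
18 | CNP0304114.1, with one ring as the 6-methyl-2,3,4,5-tetrahydropyridine (imine ring 2R,5S; piperidine ring 2R,5S,6S) | CC1=N[C@@H]2CCCCCCCC(=O)O[C@H]3CC[C@@H](CCCCCCCC(=O)O[C@H]1CC2)N[C@H]3C | target

**Totals**
Total step count: 9. Longest linear sequence: 9 steps (from 1; the route is linear and 11 is used twice in step 7).

**Three steps most likely to fail**

Step 9 (new method). Risks: if the mono-ammonium state is not clean, selectivity falls back toward the statistical level (at most about half mono-imine, with 15 recovered). Chlorine transfer between nitrogens after DBU addition, the regio-isomeric imine and base-induced epimerisation at the acyloxy-bearing carbon next to C=N are further risks. Fallback with known chemistry, setting out from 15 and returning at 18: 15 is treated with Boc2O (1.0 equiv, dioxane, 60 °C) and the statistical mixture is separated to give mono-N-Boc diamine F8, with 15 and the bis-carbamate recycled. NCS (CH2Cl2, 0 °C) chlorinates the only free N–H to give N-chloro-N'-Boc diamine F9. DBU (toluene, 40 °C) gives N'-Boc mono-imine F10, and TFA (CH2Cl2, 0 °C), then NaHCO3 wash, gives 18.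

Step 7 (cyclodimerisation). Risks: monomeric bridged lactone and open-chain oligomers compete with the 26-membered dimer. Fallback, setting out from 10 and 11 and returning at 14: part of the step 6 material is taken off after the hydrogenation stage as keto acid 10. 11 is esterified (allyl bromide, K2CO3, DMF) to N-SES carpamic acid allyl ester F1. Intermolecular Yamaguchi esterification of 10 with F1 gives keto diester F2, which can only be the head-to-tail hetero-coupled product. NaBH4 (MeOH, −40 °C) gives hydroxy diester F3, and Pd(PPh3)4/morpholine (THF) gives seco acid F4. A unimolecular Yamaguchi macrolactonisation at high dilution closes F4 to 14.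

Step 8 (SES removal on the macrocycle). Risks: sluggish cleavage of the hindered sulfonamides and fluoride-induced ester cleavage at 95 °C. Fallback, setting out from 11 and returning at 15: SES is removed at the monomer stage (CsF, DMF, 95 °C) to give carpamic acid F5. Benzyl chloroformate and Na2CO3 (dioxane/H2O) give N-benzyloxycarbonyl carpamic acid F6. Yamaguchi cyclodimerisation gives N,N'-bis(benzyloxycarbonyl) diamine F7, and hydrogenolysis (H2, Pd/C, EtOH) gives 15.

**Further compounds**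
F1 | step 7 | allyl 8-[(2R,5S,6S)-5-hydroxy-6-methyl-1-SES-piperidin-2-yl]octanoate | C[C@H]1[C@@H](O)CC[C@@H](CCCCCCCC(=O)OCC=C)N1S(=O)(=O)CC[Si](C)(C)C
F2 | step 7 | allyl 8-[(2R,5S,6S)-6-methyl-5-({8-[(2R,6S)-6-methyl-5-oxo-1-SES-piperidin-2-yl]octanoyl}oxy)-1-SES-piperidin-2-yl]octanoate | C[C@H]1C(=O)CC[C@@H](CCCCCCCC(=O)O[C@H]2CC[C@@H](CCCCCCCC(=O)OCC=C)N(S(=O)(=O)CC[Si](C)(C)C)[C@H]2C)N1S(=O)(=O)CC[Si](C)(C)C
F3 | step 7 | allyl 8-[(2R,5S,6S)-5-({8-[(2R,5S,6S)-5-hydroxy-6-methyl-1-SES-piperidin-2-yl]octanoyl}oxy)-6-methyl-1-SES-piperidin-2-yl]octanoate | C[C@H]1[C@@H](O)CC[C@@H](CCCCCCCC(=O)O[C@H]2CC[C@@H](CCCCCCCC(=O)OCC=C)N(S(=O)(=O)CC[Si](C)(C)C)[C@H]2C)N1S(=O)(=O)CC[Si](C)(C)C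
F4 | step 7 | 8-[(2R,5S,6S)-5-({8-[(2R,5S,6S)-5-hydroxy-6-methyl-1-SES-piperidin-2-yl]octanoyl}oxy)-6-methyl-1-SES-piperidin-2-yl]octanoic acid | C[C@H]1[C@@H](O)CC[C@@H](CCCCCCCC(=O)O[C@H]2CC[C@@H](CCCCCCCC(=O)O)N(S(=O)(=O)CC[Si](C)(C)C)[C@H]2C)N1S(=O)(=O)CC[Si](C)(C)C
F5 | step 8 | carpamic acid, 8-[(2R,5S,6S)-5-hydroxy-6-methylpiperidin-2-yl]octanoic acid | C[C@H]1[C@@H](O)CC[C@@H](CCCCCCCC(=O)O)N1
F6 | step 8 | 8-[(2R,5S,6S)-1-(benzyloxycarbonyl)-5-hydroxy-6-methylpiperidin-2-yl]octanoic acid | C[C@H]1[C@@H](O)CC[C@@H](CCCCCCCC(=O)O)N1C(=O)OCc2ccccc2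
F7 | step 8 | N,N'-bis(benzyloxycarbonyl) derivative of 15 | C[C@H]1[C@@H](O3)CC[C@@H](CCCCCCCC(=O)O[C@H]2CC[C@@H](CCCCCCCC3=O)N(C(=O)OCc4ccccc4)[C@H]2C)N1C(=O)OCc5ccccc5
F8 | step 9 | mono-N-(tert-butoxycarbonyl) derivative of 15 | C[C@H]1[C@@H](O3)CC[C@@H](CCCCCCCC(=O)O[C@H]2CC[C@@H](CCCCCCCC3=O)N(C(=O)OC(C)(C)C)[C@H]2C)N1
F9 | step 9 | N-chloro-N'-(tert-butoxycarbonyl) derivative of 15 | C[C@H]1[C@@H](O3)CC[C@@H](CCCCCCCC(=O)O[C@H]2CC[C@@H](CCCCCCCC3=O)N(C(=O)OC(C)(C)C)[C@H]2C)N1Cl
F10 | step 9 | N-(tert-butoxycarbonyl) derivative of 18 (carbamate on the piperidine nitrogen) | CC1=N[C@@H]2CCCCCCCC(=O)O[C@H]3CC[C@@H](CCCCCCCC(=O)O[C@H]1CC2)N(C(=O)OC(C)(C)C)[C@H]3C
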